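## Retrosynthetic overview

1. The pyranone ring is the only ring formed, and it is formed last: the one phenol oxygen para to the benzyl group opens a trans chalcone epoxide at its benzylic carbon (O1–C2 bond), followed by MOM removal.
2. The chalcone epoxide is split at the C4–C4a bond into an A/C-ring aryllithium (diarylmethane, from bromide 10) and a B-ring C6–C3 epoxy morpholine amide (16). This acylation is the late coupling.
3. Amide 16 comes from catalytic asymmetric epoxidation of a cinnamoyl morpholine amide, itself made by Heck reaction of MOM-protected 4-iodophenol with acrylic acid.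
4. Bromide 10 comes from phenol 8 by ortho-bromination and ethoxyethyl (EE) protection. Phenol 8 comes from Ir-catalysed C–H borylation/oxidation of diarylmethane 7.
5. Diarylmethane 7 comes from ortho-lithiated resorcinol bis-MOM ether and 4-(MOMO)benzaldehyde (from 4-bromophenol), then benzylic deoxygenation.

Assumption: MOMCl, DMF, Ac2O, H2O2/B2pin2, NBS, ethyl vinyl ether, morpholine and TBHP are treated as reagents and are not numbered.

## Route

**Step 1**
Reactants: 1, 4-bromophenol
Product: 2, 1-bromo-4-(methoxymethoxy)benzene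
Conditions: MOMCl, i-Pr2NEt, CH2Cl2, 0 °C → rt
Reagents that add atoms: chloromethyl methyl ether, COCCl
Why: Simple O-alkylation (Williamson-type) of the phenol; MOM is stable to the organolithium, Pd, Ir and basic steps that follow.

**Step 2**
Reactants: 2, 1-bromo-4-(methoxymethoxy)benzene
Product: 3, 4-(methoxymethoxy)benzaldehyde
Conditions: n-BuLi, THF, −78 °C; then DMF, −78 → 0 °C; aq. NH4Cl
Reagents that add atoms: N,N-dimethylformamide, CN(C)C=O
Why: Br–Li exchange at −78 °C is much faster than ortho-lithiation, and the aryllithium is formylated by DMF (Bouveault formylation).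

**Step 3**
Reactants: 4, resorcinol
Product: 5, 1,3-bis(methoxymethoxy)benzene
Conditions: MOMCl (2.6 equiv), i-Pr2NEt, CH2Cl2, 0 °C → rt
Reagents that add atoms: chloromethyl methyl ether, COCCl
Why: Double O-alkylation installs two cooperating directing groups for the next step.

**Step 4**
Reactants: 5, 1,3-bis(methoxymethoxy)benzene; 3, 4-(methoxymethoxy)benzaldehyde
Product: 6, [2,6-bis(methoxymethoxy)phenyl][4-(methoxymethoxy)phenyl]methyl acetate (racemic; used crude)
Conditions: n-BuLi, THF, 0 °C, 1 h; add 3, −78 → 0 °C; then Ac2O, 0 °C → rt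
Reagents that add atoms: acetic anhydride, CC(=O)OC(C)=O
Why: Directed ortho-metalation occurs only at C2 between the two OMOM groups; 1,2-addition to the aldehyde and in situ acetylation of the alkoxide follow (the new stereocentre is removed in step 5).

**Step 5**
Reactants: 6, diarylmethyl acetate
Product: 7, 1,3-bis(methoxymethoxy)-2-[4-(methoxymethoxy)benzyl]benzene
Conditions: H2 (1 atm), 10% Pd/C, Et3N (1.2 equiv), EtOAc, rt
Reagents that add atoms: none
Why: Hydrogenolysis of a doubly benzylic acetate; the aryl MOM acetals are not benzylic C–O bonds and are untouched under the buffered conditions.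

**Step 6**
Reactants: 7, the diarylmethane
Product: 8, 3,5-bis(methoxymethoxy)-4-[4-(methoxymethoxy)benzyl]phenol
Conditions: [Ir(OMe)(cod)]2 (1.5 mol %), dtbpy (3 mol %), B2pin2 (0.75 equiv), THF, 80 °C; then 30% H2O2, aq. NaOH, THF, 0 °C
Reagents that add atoms: hydrogen peroxide, OO (the phenolic O); B2pin2 is transient and leaves no atoms
Why: Sterically controlled Ir-catalysed C–H borylation takes the only C–H with no ortho substituent (para to the benzyl group), and ipso-oxidation of the ArBpin gives the phenol.

**Step 7**
Reactants: 8, the phenol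
Product: 9, 2-bromo-3,5-bis(methoxymethoxy)-4-[4-(methoxymethoxy)benzyl]phenol
Conditions: NBS (1.0 equiv), CH2Cl2, −78 → −40 °C, dark
Reagents that add atoms: N-bromosuccinimide, O=C1CCC(=O)N1Br
Why: Electrophilic aromatic bromination at one of the two equivalent positions ortho to the free OH (para is blocked); low temperature and 1.0 equiv limit dibromination.

**Step 8**
Reactants: 9, the bromophenol
Product: 10, 2-bromo-1-(1-ethoxyethoxy)-3,5-bis(methoxymethoxy)-4-[4-(methoxymethoxy)benzyl]benzene (racemic at the acetal carbon)
Conditions: ethyl vinyl ether (5 equiv), PPTS (5 mol %), CH2Cl2, 0 °C → rt; Et3N quench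
Reagents that add atoms: ethyl vinyl ether, C=COCC
Why: Acid-catalysed acetalisation marks the one oxygen para to the benzyl group with an EE group that is far more acid-labile than MOM and stable to t-BuLi.

**Step 9**
Reactants: 11, 4-iodophenol
Product: 12, 1-iodo-4-(methoxymethoxy)benzene
Conditions: MOMCl, i-Pr2NEt, CH2Cl2, 0 °C → rt
Reagents that add atoms: chloromethyl methyl ether, COCCl
Why: Phenol O-alkylation, as in step 1.

**Step 10**
Reactants: 12, 1-iodo-4-(methoxymethoxy)benzene; 13, acrylic acid
Product: 14, (E)-3-[4-(methoxymethoxy)phenyl]prop-2-enoic acid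
Conditions: Pd(OAc)2 (2 mol %), Et3N (3 equiv), MeCN, 80 °C; cold citric acid work-up
Reagents that add atoms: none
Why: Mizoroki–Heck arylation; syn insertion and syn β-hydride elimination give the E-cinnamic acid only.

**Step 11**
Reactants: 14, the cinnamic acid
Product: 15, (E)-3-[4-(methoxymethoxy)phenyl]-1-(morpholin-4-yl)prop-2-en-1-one
Conditions: morpholine, EDC·HCl, HOBt, CH2Cl2, 0 °C → rt
Reagents that add atoms: morpholine, C1COCCN1
Why: Carbodiimide amide coupling; the morpholine amide is a good epoxidation substrate and later behaves as a Weinreb-type acylating agent.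

**Step 12**
Reactants: 15, the cinnamoyl morpholine amide
Product: 16, [(2R,3S)-3-[4-(methoxymethoxy)phenyl]oxiran-2-yl](morpholin-4-yl)methanone (trans)
Conditions: Sm(O-i-Pr)3/(S)-BINOL/Ph3As=O (1:1:1, 10 mol %), TBHP (1.5 equiv, decane), 4 Å MS, THF, rt
Reagents that add atoms: tert-butyl hydroperoxide, CC(C)(C)OO (epoxide O)
Why: Shibasaki lanthanide–BINOL nucleophilic epoxidation of an unsaturated amide; the E-alkene gives the trans epoxide, and the (S)-BINOL complex is taken (from recalled cinnamamide precedent, to be confirmed by rotation/CD) to give the (2R,3S) enantiomer, whose C2 becomes C3 (R) of the target.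

**Step 13**
Reactants: 10, the aryl bromide; 16, the epoxy amide
Product: 17, {6-(1-ethoxyethoxy)-2,4-bis(methoxymethoxy)-3-[4-(methoxymethoxy)benzyl]phenyl}{(2R,3S)-3-[4-(methoxymethoxy)phenyl]oxiran-2-yl}methanone (mixture of acetal epimers)
Conditions: t-BuLi (2.05 equiv), THF, −78 °C, 20 min; add 16 (0.9 equiv), −78 → −40 °C; pH 7 buffer
Reagents that add atoms: none
Why: Br–Li exchange outpaces any deprotonation, and the aryllithium acylates on the morpholine amide through a stable tetrahedral intermediate (Weinreb-type ketone synthesis), leaving both epoxide stereocentres untouched.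

**Step 14**
Reactants: 17, the epoxy ketone
Product: 18, gericudranin E, (2R,3R)-3,5,7-trihydroxy-6-(4-hydroxybenzyl)-2-(4-hydroxyphenyl)chroman-4-one
Conditions: CSA (0.1 equiv), MeOH–CH2Cl2 (1:5), 0 °C → rt; then 3 M HCl in MeOH, 45 °C (one pot, two stages)
Reagents that add atoms: none
Why: Mild acid removes only the EE group, so only the oxygen para to the benzyl group is free to open the protonated epoxide at the p-alkoxy-stabilised benzylic carbon (6-endo, inversion, giving C2 R and the trans ring); C3 keeps its R configuration, and HCl/MeOH then cleaves the four MOM ethers.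

## Compound list

1 | 4-bromophenol | Oc1ccc(Br)cc1 | starting material
2 | 1-bromo-4-(methoxymethoxy)benzene | COCOc1ccc(Br)cc1 | intermediate
3 | 4-(methoxymethoxy)benzaldehyde | COCOc1ccc(C=O)cc1 | intermediate
4 | resorcinol | Oc1cccc(O)c1 | starting material
5 | 1,3-bis(methoxymethoxy)benzene | COCOc1cccc(OCOC)c1 | intermediate
6 | [2,6-bis(methoxymethoxy)phenyl][4-(methoxymethoxy)phenyl]methyl acetate (racemic) | CC(=O)OC(c1ccc(OCOC)cc1)c1c(OCOC)cccc1OCOC | intermediate
7 | 1,3-bis(methoxymethoxy)-2-[4-(methoxymethoxy)benzyl]benzene | COCOc1ccc(Cc2c(OCOC)cccc2OCOC)cc1 | intermediate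
8 | 3,5-bis(methoxymethoxy)-4-[4-(methoxymethoxy)benzyl]phenol | COCOc1ccc(Cc2c(OCOC)cc(O)cc2OCOC)cc1 | intermediate
9 | 2-bromo-3,5-bis(methoxymethoxy)-4-[4-(methoxymethoxy)benzyl]phenol | COCOc1ccc(Cc2c(OCOC)cc(O)c(Br)c2OCOC)cc1 | intermediate
10 | 2-bromo-1-(1-ethoxyethoxy)-3,5-bis(methoxymethoxy)-4-[4-(methoxymethoxy)benzyl]benzene | CCOC(C)Oc1cc(OCOC)c(Cc2ccc(OCOC)cc2)c(OCOC)c1Br | intermediate
11 | 4-iodophenol | Oc1ccc(I)cc1 | starting material
12 | 1-iodo-4-(methoxymethoxy)benzene | COCOc1ccc(I)cc1 | intermediate
13 | acrylic acid | C=CC(=O)O | starting material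
14 | (E)-3-[4-(methoxymethoxy)phenyl]prop-2-enoic acid | COCOc1ccc(/C=C/C(=O)O)cc1 | intermediate
15 | (E)-3-[4-(methoxymethoxy)phenyl]-1-(morpholin-4-yl)prop-2-en-1-one | COCOc1ccc(/C=C/C(=O)N2CCOCC2)cc1 | intermediate
16 | [(2R,3S)-3-[4-(methoxymethoxy)phenyl]oxiran-2-yl](morpholin-4-yl)methanone | O=C(N1CCOCC1)[C@@H]2O[C@H]2c3ccc(OCOC)cc3 | intermediate
17 | {6-(1-ethoxyethoxy)-2,4-bis(methoxymethoxy)-3-[4-(methoxymethoxy)benzyl]phenyl}{(2R,3S)-3-[4-(methoxymethoxy)phenyl]oxiran-2-yl}methanone | O=C([C@@H]1O[C@H]1c2ccc(OCOC)cc2)c3c(OC(C)OCC)cc(OCOC)c(Cc4ccc(OCOC)cc4)c3OCOC | intermediate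
18 | gericudranin E, (2R,3R)-3,5,7-trihydroxy-6-(4-hydroxybenzyl)-2-(4-hydroxyphenyl)chroman-4-one | O=C1c2c(cc(O)c(Cc3ccc(O)cc3)c2O)O[C@H](c2ccc(O)cc2)[C@H]1O | target

## Summary

Total steps: 14.
Longest linear sequence: 9 steps (1 → 2 → 4 → 5 → 6 → 7 → 8 → 13 → 14). The resorcinol line is 8 steps and the 4-iodophenol line is 6.

Three steps most likely to fail:

- **Step 12 (asymmetric epoxidation).** The electron-rich cinnamoyl amide may react slowly or with low ee, and the facial sense is the least certain point of the route. Fallback: move the stereo-induction after the coupling. Add the aryllithium from 10 to the unsaturated amide 15 to give the chalcone, then epoxidise the enone by Juliá–Colonna epoxidation (poly-L-leucine, urea–H2O2, DBU), which gives the same (αR,βS)-epoxy ketone 17.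
- **Step 13 (aryllithium acylation).** The hindered 2,6-dialkoxyaryllithium may deprotonate or open the epoxy amide instead of acylating. Fallback: acylate the aryllithium with N-methoxy-N-methylacetamide to give the acetophenone, condense it with aldehyde 3 (Claisen–Schmidt) to the chalcone, and epoxidise asymmetrically as above.
- **Step 14 (acid cascade).** Risks are aroyl migration, methanolysis of the epoxide and partial C2 epimerisation. Fallback: open the epoxide of 17 with BnSH/SnCl4 to the β-benzylthio-α-hydroxy ketone, remove the EE group, close the ring with a thiophilic Lewis acid (AgBF4), and only then remove the MOM groups.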